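**Retrosynthetic overview**

- Ring locants: C1 (quaternary epoxide carbon bearing C7H2OBz), C2 (CHOBz), C3 (CHOH), C4=C5, C6 (epoxide CH). The strategy rests on the array C7–C1–C6–C5=C4 of the cyclohexene ring, a γ,δ-unsaturated acyl unit whose α-carbon C1 is fully substituted and oxygenated, which is the imprint of a [3,3] shift.
- The oxirane comes from a trans C1–OH/C6–OMs pair, the two benzoates from a C7/C2 diol whose tertiary C1–OH neighbour does not acylate, and C7H2OH from a carboxylic acid.
- Cyclohexene acid 16 comes from the silyl ketene acetal of δ-lactone 13 (C7 carbonyl, ring oxygen on C4, E-alkoxyvinyl C5=C6 on C4): C1–C6 forms as C4–O breaks.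
- Lactone 13 comes from L-gulono-1,4-lactone: amide opening, O4 silylation, relactonisation onto O5, C6 oxidation, one-carbon Wittig homologation.
- Order of ring formation: δ-lactone (temporary), then the carbocycle (step 10), then the oxirane (step 15).

Key step: step 10

Assumptions: compounds 1–13 carry carbohydrate locants; from step 10 on the ring locants above are used (ring C1…C6 = sugar C2…C7, C7 = sugar C1), and β is the ring face that carries C7. The Wittig step is taken to give both enol ether geometries; only the chromatographically separated E isomer is carried on.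

**Route**

Step 1
Reactants: 1 L-gulono-1,4-lactone
Product: 2 2,3:5,6-di-O-isopropylidene-L-gulono-1,4-lactone
Conditions: 2,2-dimethoxypropane, acetone, TsOH·H2O (cat.), rt
Reagents that add atoms: 2,2-dimethoxypropane COC(C)(C)OC
Why: Acid-catalysed transacetalisation (acetonide formation) engages the cis-2,3-diol of the γ-lactone and the terminal 5,6-diol as two dioxolanes and leaves O4 in the lactone, so no stereocentre is touched.

Step 2
Reactants: 2 2,3:5,6-di-O-isopropylidene-L-gulono-1,4-lactone
Product: 3 N-methoxy-N-methyl-2,3:5,6-di-O-isopropylidene-L-gulonamide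
Conditions: MeNH(OMe)·HCl, i-PrMgCl, THF, −20 → 0 °C
Reagents that add atoms: N,O-dimethylhydroxylamine hydrochloride CNOC.Cl
Why: Aminolysis of the γ-lactone by the chloromagnesium amide (Weinreb amide formation) opens the ring without epimerisation and frees O4–H as the only hydroxyl.

Step 3
Reactants: 3 N-methoxy-N-methyl-2,3:5,6-di-O-isopropylidene-L-gulonamide
Product: 4 N-methoxy-N-methyl-2,3:5,6-di-O-isopropylidene-4-O-triisopropylsilyl-L-gulonamide
Conditions: i-Pr3SiOTf, 2,6-lutidine, CH2Cl2, 0 °C → rt (crude 3 used at once)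
Reagents that add atoms: triisopropylsilyl trifluoromethanesulfonate CC(C)[Si](C(C)C)(C(C)C)OS(=O)(=O)C(F)(F)F
Why: Silyl triflate silylation is fast enough for the hindered C4 hydroxyl and caps it before the hydroxy amide relactonises, which later forces the lactone onto O5.

Step 4
Reactants: 4 N-methoxy-N-methyl-2,3:5,6-di-O-isopropylidene-4-O-triisopropylsilyl-L-gulonamide
Product: 5 4-O-triisopropylsilyl-L-gulono-1,5-lactone
Conditions: TFA/H2O (9:1), 0 °C → rt; toluene azeotrope
Reagents that add atoms: none
Why: Aqueous acid hydrolyses both acetonides (the triisopropylsilyl ether should tolerate short exposure) and, with O4 blocked, acid-catalysed lactonisation of the N-methoxy-N-methylamide can only use the 5-OH, giving the six-membered lactone.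

Step 5
Reactants: 5 4-O-triisopropylsilyl-L-gulono-1,5-lactone
Product: 6 2,3,6-tri-O-triethylsilyl-4-O-triisopropylsilyl-L-gulono-1,5-lactone
Conditions: Et3SiOTf, 2,6-lutidine, CH2Cl2, −78 → 0 °C
Reagents that add atoms: triethylsilyl trifluoromethanesulfonate CC[Si](CC)(CC)OS(=O)(=O)C(F)(F)F
Why: Exhaustive silylation with the silyl triflate protects the two secondary hydroxyls and the primary one in one operation, with a base too weak to open or epimerise the lactone.

Step 6
Reactants: 6 2,3,6-tri-O-triethylsilyl-4-O-triisopropylsilyl-L-gulono-1,5-lactone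
Product: 7 2,3-di-O-triethylsilyl-4-O-triisopropylsilyl-L-gulono-1,5-lactone-6-al (C6 aldehyde)
Conditions: (COCl)2, DMSO, CH2Cl2, −78 → −30 °C; Et3N, −78 → 0 °C; used crude
Reagents that add atoms: none
Why: Under Swern conditions the unhindered primary triethylsilyl ether is cleaved by the chlorosulfonium salt and oxidised in the same flask (oxidative desilylation), the secondary silyl ethers stay, and the cold amine quench limits epimerisation at C5.

Step 7
Reactants: 8 4-methoxybenzyl alcohol
Product: 9 4-methoxybenzyl (methylthio)methyl ether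
Conditions: NaH, ClCH2SMe, NaI (cat.), THF, 0 °C → rt
Reagents that add atoms: chloromethyl methyl sulfide CSCCl
Why: Williamson etherification of the sodium alkoxide with the activated chloromethyl sulfide gives the O,S-acetal that serves as a masked chloromethyl ether.

Step 8
Reactants: 9 4-methoxybenzyl (methylthio)methyl ether
Product: 11 [(4-methoxybenzyloxy)methyl]triphenylphosphonium chloride, via chloromethyl ether 10 (not isolated)
Conditions: SO2Cl2, CH2Cl2, −78 °C; volatiles removed in vacuo; PPh3, toluene, rt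
Reagents that add atoms: sulfuryl chloride O=S(=O)(Cl)Cl; triphenylphosphine c1ccc(cc1)P(c1ccccc1)c1ccccc1
Why: Sulfuryl chloride converts the methylthiomethyl ether into the chloromethyl ether without free HCl (which would cleave the PMB ether), and SN2 quaternisation of PPh3 gives the Wittig salt.

Step 9
Reactants: 7 C6 aldehyde; 11 [(4-methoxybenzyloxy)methyl]triphenylphosphonium chloride
Product: 13 (E)-6-deoxy-7-O-(4-methoxybenzyl)-2,3-di-O-triethylsilyl-4-O-triisopropylsilyl-L-gulo-hept-6-enono-1,5-lactone, via ylide 12 (not isolated)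
Conditions: 11, NaN(SiMe3)2, THF, −78 → 0 °C; then 7, −78 → −20 °C; chromatography on Et3N-washed silica
Reagents that add atoms: none
Why: Wittig olefination of the aldehyde, far more electrophilic than the lactone, with the alkoxymethylene ylide at low temperature adds C7 and its oxygen; both alkene geometries are expected and the E isomer is separated.

Step 10
Reactants: 13 (E)-enol ether lactone
Product: 16 1α,2β-bis(triethylsilyloxy)-3α-(triisopropylsilyloxy)-6β-(4-methoxybenzyloxy)cyclohex-4-ene-1β-carboxylic acid, via silyl ketene acetal 14 (not isolated), via trimethylsilyl ester 15 (not isolated)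
Conditions: LiN(i-Pr)2, Me3SiCl/Et3N, THF, −78 °C → rt; toluene, 70 °C; aq. citric acid
Reagents that add atoms: chlorotrimethylsilane C[Si](C)(C)Cl (silicon groups of 14 and 15)
Why: LiN(i-Pr)2 removes the C1 hydrogen while Me3SiCl is already present, so the enolate is O-silylated to cyclic ketene acetal 14, which on warming undergoes a concerted [3,3]-sigmatropic shift (C1–C6 forms as C4–O breaks); hydrolysis of silyl ester 15 gives 16. The closest known reaction type is the ring-contracting Ireland–Claisen rearrangement of silyl ketene acetals of 6-alkenyl lactones. The cyclohexene closes by this sigmatropic C–C bond formation across the lactone, the alkenyl arm bridging C4 and C1 in a boat, bicyclo[2.2.2]octene-like transition state that the six-membered lactone enforces. The quaternary centre C1 is set by chirality transfer from C4: the arm reaches only the ketene acetal face on which it sits, so the carboxyl ends up cis to the C2 oxygen and trans to the C3 oxygen, and the original configuration at C1 of 13 is erased and irrelevant. C6 is set by the E enol ether geometry, which in the boat array puts its oxygen on the carboxyl face, trans to the C1 oxygen. The step needs O-silylation to outrun loss of the C2 silyloxy group (internal Me3SiCl quench at −78 °C) and a single alkene geometry (pure E-13); the donor oxygen on C6 should lower the barrier.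

Step 11
Reactants: 16 cyclohexene acid
Product: 17 [1α,2β-bis(triethylsilyloxy)-3α-(triisopropylsilyloxy)-6β-(4-methoxybenzyloxy)cyclohex-4-en-1β-yl]methanol
Conditions: LiAlH4, THF, 0 °C → rt
Reagents that add atoms: none
Why: LiAlH4 reduces the hindered carboxylic acid to the neopentyl-type primary alcohol and leaves silyl ethers, the PMB ether and the isolated alkene untouched.

Step 12
Reactants: 17 bis(triethylsilyl) ether alcohol
Product: 18 1β-(hydroxymethyl)-6β-(4-methoxybenzyloxy)-3α-(triisopropylsilyloxy)cyclohex-4-ene-1α,2β-diol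
Conditions: HF·pyridine, pyridine, THF, 0 °C → rt
Reagents that add atoms: none
Why: Pyridine-buffered HF·pyridine cleaves triethylsilyl ethers, the tertiary one included, much faster than the secondary triisopropylsilyl ether (steric selectivity of desilylation), and the allylic PMB ether is stable to it.

Step 13
Reactants: 18 triol
Product: 19 C7,O2-dibenzoate of 18 (C1α tertiary hydroxyl free)
Conditions: BzCl, pyridine, DMAP (cat.), CH2Cl2, 0 → 40 °C
Reagents that add atoms: benzoyl chloride O=C(Cl)c1ccccc1
Why: Nucleophile-catalysed acylation esterifies the primary and the secondary hydroxyl while the tertiary C1 hydroxyl is too hindered to react, so O1 and O2 are told apart without a protecting group.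

Step 14
Reactants: 19 dibenzoate PMB ether
Product: 20 1β-(benzoyloxymethyl)-2β-benzoyloxy-3α-(triisopropylsilyloxy)cyclohex-4-ene-1α,6β-diol
Conditions: DDQ, CH2Cl2/pH 7 phosphate buffer, 0 °C → rt
Reagents that add atoms: none
Why: DDQ oxidises the electron-rich PMB ether by hydride abstraction and water hydrolyses the oxocarbenium ion, freeing the C6 hydroxyl without touching benzoates, silyl ether or alkene.

Step 15
Reactants: 20 trans-1α,6β-diol
Product: 22 1α,6α-epoxide (3-O-triisopropylsilyl ether of the target), via mesylate 21 (not isolated)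
Conditions: MsCl, Et3N, CH2Cl2, −20 °C; then DBU, 0 °C → rt
Reagents that add atoms: methanesulfonyl chloride CS(=O)(=O)Cl (sulfonate of 21)
Why: Sulfene-type mesylation takes the secondary allylic C6 hydroxyl in preference to the tertiary one, and the base then triggers intramolecular Williamson (3-exo-tet) displacement by the C1 oxygen with inversion at C6 through the trans-diaxial conformer; E2 is not possible because C6 has no sp3 β-hydrogen.

Step 16
Reactants: 22 epoxide silyl ether
Product: 23 target, [(1α,6α)-epoxy-2β-benzoyloxy-3α-hydroxycyclohex-4-en-1β-yl]methyl benzoate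
Conditions: Bu4NF, AcOH (1:1), THF, 0 °C → rt
Reagents that add atoms: none
Why: Acetic acid-buffered fluoride cleaves the silyl ether without generating a free C3 alkoxide, so the neighbouring benzoate does not migrate and the vinyl epoxide is not exposed to acid.

**Compound list**

1 | L-gulono-1,4-lactone | O=C1[C@@H](O)[C@@H](O)[C@H](O1)[C@@H](O)CO | starting material
2 | 2,3:5,6-di-O-isopropylidene-L-gulono-1,4-lactone | O=C1[C@H]2OC(C)(C)O[C@H]2[C@H](O1)[C@@H]3COC(C)(C)O3 | intermediate
3 | N-methoxy-N-methyl-2,3:5,6-di-O-isopropylidene-L-gulonamide | CON(C)C(=O)[C@H]1OC(C)(C)O[C@H]1[C@H](O)[C@@H]2COC(C)(C)O2 | intermediate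
4 | N-methoxy-N-methyl-2,3:5,6-di-O-isopropylidene-4-O-triisopropylsilyl-L-gulonamide | CON(C)C(=O)[C@H]1OC(C)(C)O[C@H]1[C@H](O[Si](C(C)C)(C(C)C)C(C)C)[C@@H]2COC(C)(C)O2 | intermediate
5 | 4-O-triisopropylsilyl-L-gulono-1,5-lactone | O=C1O[C@@H](CO)[C@@H](O[Si](C(C)C)(C(C)C)C(C)C)[C@H](O)[C@@H]1O | intermediate
6 | 2,3,6-tri-O-triethylsilyl-4-O-triisopropylsilyl-L-gulono-1,5-lactone | O=C1O[C@@H](CO[Si](CC)(CC)CC)[C@@H](O[Si](C(C)C)(C(C)C)C(C)C)[C@H](O[Si](CC)(CC)CC)[C@@H]1O[Si](CC)(CC)CC | intermediate
7 | 2,3-di-O-triethylsilyl-4-O-triisopropylsilyl-L-gulono-1,5-lactone-6-al | O=C1O[C@@H](C=O)[C@@H](O[Si](C(C)C)(C(C)C)C(C)C)[C@H](O[Si](CC)(CC)CC)[C@@H]1O[Si](CC)(CC)CC | intermediate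
8 | 4-methoxybenzyl alcohol | COc1ccc(CO)cc1 | starting material
9 | 4-methoxybenzyl (methylthio)methyl ether | COc1ccc(COCSC)cc1 | intermediate
10 | 4-methoxybenzyl chloromethyl ether | COc1ccc(COCCl)cc1 | intermediate
11 | [(4-methoxybenzyloxy)methyl]triphenylphosphonium chloride | COc1ccc(COC[P+](c2ccccc2)(c2ccccc2)c2ccccc2)cc1.[Cl-] | intermediate
12 | (4-methoxybenzyloxy)methylenetriphenylphosphorane | COc1ccc(COC=P(c2ccccc2)(c2ccccc2)c2ccccc2)cc1 | intermediate
13 | (E)-6-deoxy-7-O-(4-methoxybenzyl)-2,3-di-O-triethylsilyl-4-O-triisopropylsilyl-L-gulo-hept-6-enono-1,5-lactone | O=C1O[C@@H](/C=C/OCc2ccc(OC)cc2)[C@@H](O[Si](C(C)C)(C(C)C)C(C)C)[C@H](O[Si](CC)(CC)CC)[C@@H]1O[Si](CC)(CC)CC | intermediate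
14 | cyclic trimethylsilyl ketene acetal of 13 | C[Si](C)(C)OC1=C(O[Si](CC)(CC)CC)[C@@H](O[Si](CC)(CC)CC)[C@H](O[Si](C(C)C)(C(C)C)C(C)C)[C@H](/C=C/OCc2ccc(OC)cc2)O1 | intermediate
15 | trimethylsilyl ester of 16 | C[Si](C)(C)OC(=O)[C@]1(O[Si](CC)(CC)CC)[C@H](OCc2ccc(OC)cc2)C=C[C@@H](O[Si](C(C)C)(C(C)C)C(C)C)[C@@H]1O[Si](CC)(CC)CC | intermediate
16 | 1α,2β-bis(triethylsilyloxy)-3α-(triisopropylsilyloxy)-6β-(4-methoxybenzyloxy)cyclohex-4-ene-1β-carboxylic acid | OC(=O)[C@]1(O[Si](CC)(CC)CC)[C@H](OCc2ccc(OC)cc2)C=C[C@@H](O[Si](C(C)C)(C(C)C)C(C)C)[C@@H]1O[Si](CC)(CC)CC | intermediate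
17 | [1α,2β-bis(triethylsilyloxy)-3α-(triisopropylsilyloxy)-6β-(4-methoxybenzyloxy)cyclohex-4-en-1β-yl]methanol | OC[C@]1(O[Si](CC)(CC)CC)[C@H](OCc2ccc(OC)cc2)C=C[C@@H](O[Si](C(C)C)(C(C)C)C(C)C)[C@@H]1O[Si](CC)(CC)CC | intermediate
18 | 1β-(hydroxymethyl)-6β-(4-methoxybenzyloxy)-3α-(triisopropylsilyloxy)cyclohex-4-ene-1α,2β-diol | OC[C@]1(O)[C@H](OCc2ccc(OC)cc2)C=C[C@@H](O[Si](C(C)C)(C(C)C)C(C)C)[C@@H]1O | intermediate
19 | C7,O2-dibenzoate of 18 | O=C(OC[C@]1(O)[C@H](OCc2ccc(OC)cc2)C=C[C@@H](O[Si](C(C)C)(C(C)C)C(C)C)[C@@H]1OC(=O)c1ccccc1)c1ccccc1 | intermediate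
20 | 1β-(benzoyloxymethyl)-2β-benzoyloxy-3α-(triisopropylsilyloxy)cyclohex-4-ene-1α,6β-diol | O=C(OC[C@]1(O)[C@H](O)C=C[C@@H](O[Si](C(C)C)(C(C)C)C(C)C)[C@@H]1OC(=O)c1ccccc1)c1ccccc1 | intermediate
21 | 6β-methanesulfonate of 20 | O=C(OC[C@]1(O)[C@H](OS(C)(=O)=O)C=C[C@@H](O[Si](C(C)C)(C(C)C)C(C)C)[C@@H]1OC(=O)c1ccccc1)c1ccccc1 | intermediate
22 | 3-O-triisopropylsilyl ether of the target (1α,6α-epoxide) | O=C(OC[C@]12O[C@H]1C=C[C@@H](O[Si](C(C)C)(C(C)C)C(C)C)[C@@H]2OC(=O)c1ccccc1)c1ccccc1 | intermediate
23 | CNP0285759.2, [(1α,6α)-epoxy-2β-benzoyloxy-3α-hydroxycyclohex-4-en-1β-yl]methyl benzoate | O=C(OC[C@]12O[C@H]1C=C[C@@H](O)[C@@H]2OC(=O)c1ccccc1)c1ccccc1 | target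

**Step count and risks**

Total step count: 16. Longest linear sequence: 14 steps (1 to 23 through steps 1–6 and 9–16).

Steps most likely to fail:

1. Step 10. The lithium enolate may lose the C2 silyloxy group (E1cB) before it is silylated. The two triethylsilyl ethers may also crowd the boat array, so that ionisation of the doubly activated allylic C4–O bond and loss of the chirality to be transferred compete with the shift.
Fallback: set out from 13 and remove both triethylsilyl ethers with Bu4NF/AcOH in THF to give the 2,3-diol lactone F1. Treat F1 with LiN(i-Pr)2 (3.3 equiv, THF, −78 → −40 °C), so that both hydroxyls are alkoxides and the enolate carries a β-oxido group that cannot leave (the dianion variant of the ester enolate Claisen rearrangement of hydroxy esters). Silylate all three oxygens with Me3SiCl to the smaller tris(trimethylsilyl) ketene acetal F2 and warm to 60 °C; the same [3,3] shift gives silyl ester F3. Citric acid in methanol strips the trimethylsilyl groups to dihydroxy acid F4, and LiAlH4 reduction of F4 gives triol 18, where the route is rejoined (step 12 is then not needed).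

2. Step 9. The basic ylide may give mainly the Z enol ether, or epimerise C5 of the α-acyloxy aldehyde before it adds.
Fallback: set out from 7 and use base-free Takai–Utimoto borylolefination (CrCl2, Cl2CHB(pin), LiI, THF, rt) to give the (E)-alkenyl pinacol boronate F5, the E geometry coming from the geminal dichromium reagent. Oxidative C–O coupling of F5 with 4-methoxybenzyl alcohol 8 (Cu(OAc)2, Et3N, CH2Cl2, air, rt) proceeds with retention of alkene geometry and returns to 13.

3. Step 15. The allylic mesylate may undergo chloride substitution with allylic transposition, or a benzoyl group may shift to the tertiary alkoxide, before the oxirane closes.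
Fallback: set out from diol 20 and close the oxirane by Mitsunobu cyclodehydration (PPh3, diisopropyl azodicarboxylate, toluene, 0 → 60 °C). Only the secondary C6 hydroxyl is activated as the oxyphosphonium ion and is displaced with inversion by the C1 hydroxyl under neutral conditions, with no sulfonate and no base, returning to 22.

Further compounds
F1 | step 10 | (E)-6-deoxy-7-O-(4-methoxybenzyl)-4-O-triisopropylsilyl-L-gulo-hept-6-enono-1,5-lactone (2,3-diol) | O=C1O[C@@H](/C=C/OCc2ccc(OC)cc2)[C@@H](O[Si](C(C)C)(C(C)C)C(C)C)[C@H](O)[C@@H]1O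
F2 | step 10 | tris(trimethylsilyl) ketene acetal of F1 | C[Si](C)(C)OC1=C(O[Si](C)(C)C)[C@@H](O[Si](C)(C)C)[C@H](O[Si](C(C)C)(C(C)C)C(C)C)[C@H](/C=C/OCc2ccc(OC)cc2)O1
F3 | step 10 | trimethylsilyl 1α,2β-bis(trimethylsilyloxy)-3α-(triisopropylsilyloxy)-6β-(4-methoxybenzyloxy)cyclohex-4-ene-1β-carboxylate | C[Si](C)(C)OC(=O)[C@]1(O[Si](C)(C)C)[C@H](OCc2ccc(OC)cc2)C=C[C@@H](O[Si](C(C)C)(C(C)C)C(C)C)[C@@H]1O[Si](C)(C)C
F4 | step 10 | 1α,2β-dihydroxy-3α-(triisopropylsilyloxy)-6β-(4-methoxybenzyloxy)cyclohex-4-ene-1β-carboxylic acid | OC(=O)[C@]1(O)[C@H](OCc2ccc(OC)cc2)C=C[C@@H](O[Si](C(C)C)(C(C)C)C(C)C)[C@@H]1O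
F5 | step 9 | (E)-alkenyl pinacol boronate of the 2,3-di-O-triethylsilyl-4-O-triisopropylsilyl lactone | O=C1O[C@@H](/C=C/B2OC(C)(C)C(C)(C)O2)[C@@H](O[Si](C(C)C)(C(C)C)C(C)C)[C@H](O[Si](CC)(CC)CC)[C@@H]1O[Si](CC)(CC)CC
F0 | step 15 | none | none
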